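I start from the constants, and above all from two of them: the growth constant and the unzipping constant.

| flask | free monomer | initiator | temperature | time |
|---|---|---|---|---|
| oak | 12 mM | 0.97 mol% | −5 °C | 80 min |
| alder | 12 mM | 0.97 mol% | 45 °C | 80 min |
| larch | 12 mM | 0.97 mol% | 20 °C | 80 min |

    free monomer + initiator → living end + monomer in chains (k1 = 161 /M/min, Ea1 = 39.0 kJ/mol)
    free monomer + living end → monomer in chains + living end, rate k2*[living end]*[free monomer] (k2 = 1390 /M/min, Ea2 = 44.0 kJ/mol)
    monomer in chains + living end → free monomer + living end, rate k3*[living end] as long as [monomer in chains] is above zero (k3 = 1.29 /min, Ea3 = 69.0 kJ/mol)
    initiator + monomer in chains ⇌ idle complex, settled at all times (K4 = 200 /M, ΔH4 = −57.0 kJ/mol)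
    crystals ⇌ monomer in chains, rate k5*(cs5 - [monomer in chains]) while solid is left; crystals form when [monomer in chains] > cs5 (cs5 = 0.27 mM, k5 = 4.81 /min)
    initiator ⇌ dormant form (K6 = 1.3, k6 = 0.283 /min, Ea6 = 83.0 kJ/mol, ΔH6 = −52.0 kJ/mol)
    (constants at 20 °C)

* which flask leads in amount of monomer in chains, in percent of the free monomer charged ("all alike" within 1.5 percentage points) (oak / alder / larch / all alike)
* how much monomer in chains is there at the end, in percent of the free monomer charged: oak
* how much monomer in chains is there at the end, in percent of the free monomer charged: alder
* how much monomer in chains is there at the end, in percent of the free monomer charged: larch

- what is said of monomer in chains includes idle complex and crystals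
- crystals is a solid; its amount is given per volume of the solution
- at 20 °C the constants are as listed, elsewhere as the activation energies and enthalpies make them

My first way asks where the flask stops. A living end takes up free monomer in proportion to the free monomer present, and it gives monomer back at a rate that does not depend on the amount in chains, as long as some is there. The living end therefore cancels from the balance, and free monomer comes to rest at the unzipping constant divided by the growth constant. I call this the floor; the usual term is equilibrium monomer. It is 0.928 mM in larch, 2.08 mM in alder and 0.357 mM in oak. Monomer that leaves the free state stands in chains, crystals counted, so the floors promise, in the same order, 92.3%, 82.7% and 97.0%.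

My second way follows the clock. With living ends steady, the excess of free monomer over the floor decays pseudo-first-order, by a factor e per turn, and the count of turns is the growth constant times the living ends times the time they work. In a first round I take the ends as the whole initiator charge, 0.116 mM, from the start. Larch then counts 12.9 turns and alder 53.5, both far above one, so in these two flasks the clock lands on the floor and the two ways agree. Oak counts 0.0301 /min times 80 min, which is 2.41 turns, and that leaves 1.05 mM of excess. Here the ways part, and the floor is the one that cheats: it assumes an arrival that oak has not made by the end.

So I put the answer back in and go round once more for oak. Initiator meets free monomer at 0.435 /min and slips to the dormant form at 0.0118 /min, much more slowly. I reckon for oak a delay of the ends of 2.24 min and 2.64% of the charge in the dormant form, which leaves 0.113 mM of living ends. The corrected count of turns, growth constant times living ends times the time they work, is 2.28. Oak then ends with 1.55 mM of free monomer, and I commit to 87.1% in chains.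

The forecast puts larch ahead, with 92.3% there and 82.7% in alder, saying of these two flasks “so equilibrium is reached”. For oak it gives 86.6%, within 85.3% to 87.8%, which is lower than my figure by 0.50 percentage points.

The simulation gives 92.3% in larch, which leads, 82.8% in alder and 86.9% in oak. Left for 800 min, oak stands at 97.0%, level with its floor, and its count has grown to 23.4 turns. The neighbour of oak with 4.8 mM of free monomer at the same loading has fewer ends and a slower start, and counts 0.840 turns. That reckons to 52.6% in chains, and that neighbour stands at 52.4%.

Its constants are made up; the rest is arithmetic.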